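The plan cuts ring A of unit 2 (the apigenin half, C4a''–C8a''). This ring is a hexasubstituted acylphloroglucinol whose C6'' holds C8 of unit 1 (the acacetin half) between O5'' and O7''. The alternating oxygens map onto a 1,1,3-trioxygenated diene (C8a''–C8''–C7''–C6'') and an alkoxy ynone (C5''–C4a''). One Diels–Alder reaction with aromatising elimination forms C6''–C5'' and C8a''–C4a''. It builds the ring around the existing aryl–carbon bond instead of coupling two crowded arenes. It frees only O8a'', which fixes the later pyranone closure. The precursor is a 4-aryl Brassard-type silyl ketene acetal whose aryl group carries differentiated oxygens and an iodine at C4a as the future acetyl site.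

Key step: step 9

Conventions: unprimed locants belong to unit 1 and double-primed locants to unit 2. "On" means the oxygen on carbon n. Bn = benzyl, MOM = methoxymethyl, Ar* = 4,6-bis(benzyloxy)-3-iodo-2-(methoxymethoxy)phenyl. In Ar*, the ipso carbon is C8, C2 is C8a, C3 is C4a, C4 is C5 and C6 is C7.
Remark on the chemistry: the target SMILES holds no stereodescriptor, so the hindered C8–C6'' axis is made without control and the product is taken as the racemic pair of atropisomers.

Step 1
Reactants: 1 2,4,6-trihydroxybenzaldehyde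
Product: 2 2,4-bis(benzyloxy)-6-hydroxybenzaldehyde
Conditions: BnBr (2.05 equiv), K2CO3, DMF, 0 °C to rt
Reagents that add atoms: benzyl bromide, BrCc1ccccc1
Why: Williamson etherification should take the unchelated 4-OH and one ortho hydroxyl, while the last hydroxyl stays locked in the hydrogen bond to the formyl group and is kept as the future O8a.

Step 2
Reactants: 2 2,4-bis(benzyloxy)-6-hydroxybenzaldehyde
Product: 3 4,6-bis(benzyloxy)-2-hydroxy-3-iodobenzaldehyde
Conditions: NIS (1.0 equiv), MeCN, 0 °C, dark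
Reagents that add atoms: N-iodosuccinimide, O=C1CCC(=O)N1I
Why: Electrophilic aromatic iodination of 2-hydroxy-4,6-dialkoxyaryl carbonyl compounds goes to the carbon between the free hydroxyl and the neighbouring ether, since the other CH is walled in by two benzyloxy groups, and this marks C4a.

Step 3
Reactants: 3 4,6-bis(benzyloxy)-2-hydroxy-3-iodobenzaldehyde
Product: 4 4,6-bis(benzyloxy)-3-iodo-2-(methoxymethoxy)benzaldehyde
Conditions: NaH, MOMCl, DMF, 0 °C to rt
Reagents that add atoms: chloromethyl methyl ether, COCCl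
Why: O-alkylation of the sodium phenolate with a small, hard chloromethyl ether should proceed even at this flanked position and gives an acetal that is orthogonal to the benzyl ethers.

Step 4
Reactants: 4 4,6-bis(benzyloxy)-3-iodo-2-(methoxymethoxy)benzaldehyde
Product: 5 1,5-bis(benzyloxy)-2-ethynyl-4-iodo-3-(methoxymethoxy)benzene
Conditions: MeC(O)C(N2)P(O)(OMe)2, K2CO3, MeOH–THF, rt
Reagents that add atoms: dimethyl (1-diazo-2-oxopropyl)phosphonate, COP(=O)(OC)C(=[N+]=[N-])C(C)=O
Why: The Ohira–Bestmann variant of the Seyferth–Gilbert homologation adds the one missing carbon under mild basic conditions that leave the MOM acetal, the benzyl ethers and the aryl iodide untouched.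

Step 5
Reactants: 5 1,5-bis(benzyloxy)-2-ethynyl-4-iodo-3-(methoxymethoxy)benzene; 6 benzyl diazoacetate
Product: 7 benzyl 4-Ar*-but-3-ynoate
Conditions: CuI (5 mol %), MeCN, rt
Reagents that add atoms: none
Why: Copper-catalysed coupling of a terminal alkyne with a diazoacetate (copper carbene and acetylide, formal C–H insertion) gives 3-alkynoates at room temperature without base, and the reacting sp carbon lies well away from the ortho substituents.

Step 6
Reactants: 7 benzyl 4-Ar*-but-3-ynoate
Product: 9 benzyl (E)-4-Ar*-3-(benzyloxy)but-2-enoate, via allenoate 8 (not isolated)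
Conditions: BnOH (1.2 equiv), KOtBu (15 mol %), THF, 0 °C to rt
Reagents that add atoms: benzyl alcohol, OCc1ccccc1
Why: Base isomerises the 3-alkynoate to the allenoate, benzyl oxide adds to its central carbon (oxa-Michael addition) and reprotonation gives the conjugated (E)-enol ether, which sidesteps the C- versus O-alkylation problem of a β-keto ester while the benzyl ester makes transesterification degenerate.

Step 7
Reactants: 9 benzyl (E)-4-Ar*-3-(benzyloxy)but-2-enoate
Product: 11 (1Z,3Z)-4-Ar*-1,3-bis(benzyloxy)-1-(trimethylsilyloxy)buta-1,3-diene, via lithium dienolate 10 (not isolated)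
Conditions: LiN(iPr)2 (LDA), THF, −78 °C; Me3SiCl, −78 to 0 °C; pentane, filtration, used crude
Reagents that add atoms: chlorotrimethylsilane, C[Si](C)(C)Cl
Why: γ-Deprotonation of the benzylic CH2 lying cis to the ester followed by O-silylation is the standard entry to Brassard-type dienes, and allylic strain against the ester side should turn the aryl group towards the 3-benzyloxy group, which sets the (3Z) geometry.

Step 8
Reactants: 12 ethoxyacetylene
Product: 14 4-ethoxybut-3-yn-2-one, via lithium ethoxyacetylide 13 (not isolated)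
Conditions: nBuLi, THF, −78 °C; MeC(O)N(OMe)Me, −78 to −30 °C; cold aq NH4Cl
Reagents that add atoms: N-methoxy-N-methylacetamide, CC(=O)N(C)OC
Why: In the Weinreb ketone synthesis the chelated tetrahedral adduct prevents a second addition, and the cold buffered quench should release the moisture-sensitive push-pull ynone, which is used freshly prepared.

Step 9
Reactants: 11 (1Z,3Z)-4-Ar*-1,3-bis(benzyloxy)-1-(trimethylsilyloxy)buta-1,3-diene; 14 4-ethoxybut-3-yn-2-one
Product: 17 1-[3-Ar*-4-(benzyloxy)-2-ethoxy-6-hydroxyphenyl]ethan-1-one, via cyclohexadiene cycloadduct 15 (not isolated), via aryl trimethylsilyl ether 16 (not isolated)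
Conditions: 14 (2.5 equiv), PhMe (2 M), 75 °C, sealed tube under argon; then 10% aq citric acid, THF, rt
Reagents that add atoms: none
Why: Proposed new method: the closest known reaction type is the thermal cycloaddition of Brassard-type 1,1,3-trioxygenated dienes to acetylenic ketones and esters, which gives resorcinols after elimination, but neither a 4-aryl diene of this bulk nor an alkoxy-substituted ynone has been used in it. C4 of 11, the vinylogous terminus of the ketene acetal with the largest HOMO coefficient, should bond to the ethoxy-bearing β-carbon of 14 (largest LUMO coefficient) while C1 bonds to the α-carbon, either in one asynchronous [4+2] event or as Michael addition followed by 6-exo-trig attack of the allenolate carbon on the silyloxycarbenium carbon C1. Ring A of unit 2 therefore closes in an intermolecular [4+2] mode, the mixed ketal carbon of 15 expels benzyl alcohol together with the hydrogen on C6'' so that 16 is aromatic, and mild acid then frees O8a''. The selectivity needed is the diene–ynone orientation, and the matched polarity secures it, which places the aryl group between OEt and OBn and the only free hydroxyl beside the acetyl group. The (3Z) geometry keeps the aryl group on the outer side of the s-cis diene, the slim sp carbon can approach over the face held by the in-plane C7 benzyloxy group although the iodine pushes the MOM group over the other face, and the bath stays below 80 °C because ethoxyalkynes lose ethene by retro-ene reaction above about 100 °C. The two sp3 carbons of 15 vanish on aromatisation, so no stereocentre remains and the C8–C6'' axis forms as a racemate.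

Step 10
Reactants: 17 1-[3-Ar*-4-(benzyloxy)-2-ethoxy-6-hydroxyphenyl]ethan-1-one; 18 4-(benzyloxy)benzaldehyde
Product: 19 (E)-1-[3-Ar*-4-(benzyloxy)-2-ethoxy-6-hydroxyphenyl]-3-[4-(benzyloxy)phenyl]prop-2-en-1-one
Conditions: KOH (50% aq), EtOH–THF, rt
Reagents that add atoms: none
Why: Claisen–Schmidt condensation of 2-hydroxy-4,6-dialkoxyacetophenones with non-enolisable benzaldehydes is routine, gives the (E)-enone by E1cB dehydration, and leaves the MOM acetal, the ethers and the aryl iodide intact.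

Step 11
Reactants: 19 (E)-1-[3-Ar*-4-(benzyloxy)-2-ethoxy-6-hydroxyphenyl]-3-[4-(benzyloxy)phenyl]prop-2-en-1-one
Product: 21 (E)-1-{3-[3-acetyl-4,6-bis(benzyloxy)-2-hydroxyphenyl]-4-(benzyloxy)-2-ethoxy-6-hydroxyphenyl}-3-[4-(benzyloxy)phenyl]prop-2-en-1-one, via 1-ethoxyvinyl arene 20 (not isolated)
Conditions: CH2=C(OEt)SnBu3 (2 equiv), Pd(PPh3)4 (10 mol %), CuI (20 mol %), DMF, 80 °C; then 2 M HCl, THF, 45 °C
Reagents that add atoms: tributyl(1-ethoxyvinyl)stannane, C=C(OCC)[Sn](CCCC)(CCCC)CCCC; water, O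
Why: Stille coupling of the aryl iodide with the α-ethoxyvinylstannane puts a masked acetyl group exactly on C4a without any Lewis acid, and the same dilute acid then hydrolyses the enol ether and the phenolic MOM acetal while the benzyl and ethyl ethers stay.

Step 12
Reactants: 21 (E)-1-{3-[3-acetyl-4,6-bis(benzyloxy)-2-hydroxyphenyl]-4-(benzyloxy)-2-ethoxy-6-hydroxyphenyl}-3-[4-(benzyloxy)phenyl]prop-2-en-1-one; 22 4-methoxybenzaldehyde
Product: 23 (E,E)-bis-chalcone carrying the 4-methoxycinnamoyl group on C4a and the 4-(benzyloxy)cinnamoyl group on C4a''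
Conditions: KOH (50% aq), EtOH–THF, rt
Reagents that add atoms: none
Why: Claisen–Schmidt condensation at the only methyl ketone left, while the first enone, held as its electron-rich phenolate, is not expected to undergo retro-aldol exchange at room temperature, so the two B rings stay distinct.

Step 13
Reactants: 23 (E,E)-bis-chalcone
Product: 24 5,7-bis(benzyloxy)-8-{7-(benzyloxy)-2-[4-(benzyloxy)phenyl]-5-ethoxy-4-oxo-4H-chromen-6-yl}-2-(4-methoxyphenyl)-4H-chromen-4-one
Conditions: I2 (20 mol %), DMSO, 130 °C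
Reagents that add atoms: none
Why: Iodine-catalysed oxidative cyclisation of 2'-hydroxychalcones (oxa-Michael closure, then dehydrogenation with DMSO as terminal oxidant) should act on both halves at once, and each enone has a single free ortho hydroxyl (O8a and O8a''), so only the 8,6''-linked biflavone can form.

Step 14
Reactants: 24 protected biflavone
Product: 25 8-[5,7-dihydroxy-2-(4-hydroxyphenyl)-4-oxo-4H-chromen-6-yl]-5,7-dihydroxy-2-(4-methoxyphenyl)-4H-chromen-4-one (target)
Conditions: BCl3 (excess), C6HMe5, CH2Cl2, −78 °C to rt; then water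
Reagents that add atoms: none
Why: BCl3 with pentamethylbenzene as benzyl cation trap cleaves aryl benzyl ethers at low temperature, on warming the boron chelate between O4'' and O5'' lets chloride remove the peri ethyl group, and the unchelated 4'-methyl ether is inert to BCl3.

Compound list
1 | 2,4,6-trihydroxybenzaldehyde | O=Cc1c(O)cc(O)cc1O | starting material
2 | 2,4-bis(benzyloxy)-6-hydroxybenzaldehyde | O=Cc1c(O)cc(OCc2ccccc2)cc1OCc1ccccc1 | intermediate
3 | 4,6-bis(benzyloxy)-2-hydroxy-3-iodobenzaldehyde | O=Cc1c(O)c(I)c(OCc2ccccc2)cc1OCc1ccccc1 | intermediate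
4 | 4,6-bis(benzyloxy)-3-iodo-2-(methoxymethoxy)benzaldehyde | O=Cc1c(OCOC)c(I)c(OCc2ccccc2)cc1OCc1ccccc1 | intermediate
5 | 1,5-bis(benzyloxy)-2-ethynyl-4-iodo-3-(methoxymethoxy)benzene | C#Cc1c(OCOC)c(I)c(OCc2ccccc2)cc1OCc1ccccc1 | intermediate
6 | benzyl diazoacetate | [N-]=[N+]=CC(=O)OCc1ccccc1 | starting material
7 | benzyl 4-Ar*-but-3-ynoate | O=C(CC#Cc1c(OCOC)c(I)c(OCc2ccccc2)cc1OCc1ccccc1)OCc1ccccc1 | intermediate
8 | benzyl 4-Ar*-buta-2,3-dienoate (racemic allene, not isolated) | O=C(C=C=Cc1c(OCOC)c(I)c(OCc2ccccc2)cc1OCc1ccccc1)OCc1ccccc1 | intermediate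
9 | benzyl (E)-4-Ar*-3-(benzyloxy)but-2-enoate | O=C(OCc1ccccc1)/C=C(/OCc1ccccc1)Cc1c(OCOC)c(I)c(OCc2ccccc2)cc1OCc1ccccc1 | intermediate
10 | lithium dienolate of 9 (not isolated) | c1ccccc1CO/C([O-])=C/C(OCc1ccccc1)=C/c1c(OCOC)c(I)c(OCc2ccccc2)cc1OCc1ccccc1.[Li+] | intermediate
11 | (1Z,3Z)-4-Ar*-1,3-bis(benzyloxy)-1-(trimethylsilyloxy)buta-1,3-diene | c1ccccc1CO/C(O[Si](C)(C)C)=C/C(OCc1ccccc1)=C/c1c(OCOC)c(I)c(OCc2ccccc2)cc1OCc1ccccc1 | intermediate
12 | ethoxyacetylene | CCOC#C | starting material
13 | lithium ethoxyacetylide (not isolated) | [Li+].[C-]#COCC | intermediate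
14 | 4-ethoxybut-3-yn-2-one | CCOC#CC(C)=O | intermediate
15 | 1-[3-Ar*-4,6-bis(benzyloxy)-2-ethoxy-6-(trimethylsilyloxy)cyclohexa-1,4-dien-1-yl]ethan-1-one (relative configuration irrelevant, not isolated) | CCOC1=C(C(C)=O)C(OCc2ccccc2)(O[Si](C)(C)C)C=C(OCc2ccccc2)C1c1c(OCOC)c(I)c(OCc2ccccc2)cc1OCc1ccccc1 | intermediate
16 | 1-[3-Ar*-4-(benzyloxy)-2-ethoxy-6-(trimethylsilyloxy)phenyl]ethan-1-one (not isolated) | CCOc1c(C(C)=O)c(O[Si](C)(C)C)cc(OCc2ccccc2)c1-c1c(OCOC)c(I)c(OCc2ccccc2)cc1OCc1ccccc1 | intermediate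
17 | 1-[3-Ar*-4-(benzyloxy)-2-ethoxy-6-hydroxyphenyl]ethan-1-one | CCOc1c(C(C)=O)c(O)cc(OCc2ccccc2)c1-c1c(OCOC)c(I)c(OCc2ccccc2)cc1OCc1ccccc1 | intermediate
18 | 4-(benzyloxy)benzaldehyde | O=Cc1ccc(OCc2ccccc2)cc1 | starting material
19 | (E)-1-[3-Ar*-4-(benzyloxy)-2-ethoxy-6-hydroxyphenyl]-3-[4-(benzyloxy)phenyl]prop-2-en-1-one | CCOc1c(C(=O)/C=C/c2ccc(OCc3ccccc3)cc2)c(O)cc(OCc2ccccc2)c1-c1c(OCOC)c(I)c(OCc2ccccc2)cc1OCc1ccccc1 | intermediate
20 | analogue of 19 with a 1-ethoxyvinyl group in place of iodine (not isolated) | CCOc1c(C(=O)/C=C/c2ccc(OCc3ccccc3)cc2)c(O)cc(OCc2ccccc2)c1-c1c(OCOC)c(C(=C)OCC)c(OCc2ccccc2)cc1OCc1ccccc1 | intermediate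
21 | (E)-1-{3-[3-acetyl-4,6-bis(benzyloxy)-2-hydroxyphenyl]-4-(benzyloxy)-2-ethoxy-6-hydroxyphenyl}-3-[4-(benzyloxy)phenyl]prop-2-en-1-one | CCOc1c(C(=O)/C=C/c2ccc(OCc3ccccc3)cc2)c(O)cc(OCc2ccccc2)c1-c1c(O)c(C(C)=O)c(OCc2ccccc2)cc1OCc1ccccc1 | intermediate
22 | 4-methoxybenzaldehyde | COc1ccc(C=O)cc1 | starting material
23 | (E,E)-bis-chalcone: 21 with the acetyl group extended to a 4-methoxycinnamoyl group | CCOc1c(C(=O)/C=C/c2ccc(OCc3ccccc3)cc2)c(O)cc(OCc2ccccc2)c1-c1c(O)c(C(=O)/C=C/c2ccc(OC)cc2)c(OCc2ccccc2)cc1OCc1ccccc1 | intermediate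
24 | 5,7-bis(benzyloxy)-8-{7-(benzyloxy)-2-[4-(benzyloxy)phenyl]-5-ethoxy-4-oxo-4H-chromen-6-yl}-2-(4-methoxyphenyl)-4H-chromen-4-one | COc1ccc(-c2cc(=O)c3c(OCc4ccccc4)cc(OCc4ccccc4)c(-c4c(OCc5ccccc5)cc5oc(-c6ccc(OCc7ccccc7)cc6)cc(=O)c5c4OCC)c3o2)cc1 | intermediate
25 | 8-[5,7-dihydroxy-2-(4-hydroxyphenyl)-4-oxo-4H-chromen-6-yl]-5,7-dihydroxy-2-(4-methoxyphenyl)-4H-chromen-4-one | COc1ccc(-c2cc(=O)c3c(O)cc(O)c(-c4c(O)cc5oc(-c6ccc(O)cc6)cc(=O)c5c4O)c3o2)cc1 | target

Total step count: 14. Longest linear sequence: 13 (steps 1–7 and 9–14). Step 8 is a one-step side branch.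

Steps most likely to fail

Step 9. The two ortho oxygens of the aryl group may shield C4 of the diene so strongly that bond formation to the ethoxy-bearing carbon is slower than hydrolysis of the ketene acetal or thermal loss of the ynone. The donor-substituted ynone may also be too weak an acceptor. The fallback gives up the benzannulation and makes the C8–C6'' bond by Suzuki–Miyaura coupling of two finished flavone halves.
- It sets out from 22, which is condensed (KOH, EtOH) with purchased 1-[2,4-bis(benzyloxy)-6-hydroxyphenyl]ethanone to the chalcone F1.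
- I2 in DMSO closes this to 5,7-di-O-benzylacacetin F2, and NIS with catalytic CF3CO2H in MeCN iodinates C8 to the 8-iodoflavone F3.
- In parallel, purchased apigenin is benzylated at O7 and O4' (BnBr, K2CO3, DMF) to 7,4'-di-O-benzylapigenin F4.
- It is iodinated ortho to the chelated 5-hydroxyl (I2, TlOAc, CH2Cl2) to the 6-iodoflavone F5 and ethylated (EtI, K2CO3, DMF) to the 5-ethoxy-6-iodoflavone F6.
- Borylation (B2pin2, PdCl2(dppf), KOAc, dioxane) gives the 6-pinacolboronate F7.
- Coupling of F3 with F7 (Pd(OAc)2, SPhos, K3PO4, toluene–water, 100 °C) comes back to the route at 24.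

Step 11. Transmetalation at a palladium centre flanked by two ether oxygens may be slow, so that protodestannylation of the acid-sensitive stannane by the free phenol or reductive loss of iodine takes over. The fallback closes ring C of unit 1 directly at the iodophenol and needs no acetyl group.
- It sets out from 19. 2 M HCl in THF removes the MOM group to give the iodophenol chalcone F8.
- Carbonylative Sonogashira annulation with 4-ethynylanisole (PdCl2(dppf), CO, Et2NH, DMF, 90 °C; acyl-palladium alkynylation, then amine-mediated 6-endo closure) gives the flavone–chalcone F9.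
- I2 in DMSO, which also takes along any flavanone formed from the remaining enone, comes back to the route at 24.

Step 14. Chloride attack on the primary ethyl group may lag behind debenzylation. Forcing the reaction could then start to cleave the 4'-methyl ether or allow C-benzylation of the electron-rich rings. The fallback separates the two tasks.
- It sets out from 24. Hydrogenolysis (H2, Pd/C, THF–MeOH) removes the four benzyl groups to give the 5''-O-ethyl ether F10.
- Chelation-controlled dealkylation of the peri ether (AlCl3, MeCN, 60 °C, then dilute HCl) comes back to the route at 25.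

Further compounds
F1 | step 9 | (E)-1-[2,4-bis(benzyloxy)-6-hydroxyphenyl]-3-(4-methoxyphenyl)prop-2-en-1-one | COc1ccc(/C=C/C(=O)c2c(O)cc(OCc3ccccc3)cc2OCc2ccccc2)cc1
F2 | step 9 | 5,7-bis(benzyloxy)-2-(4-methoxyphenyl)-4H-chromen-4-one | COc1ccc(-c2cc(=O)c3c(OCc4ccccc4)cc(OCc4ccccc4)cc3o2)cc1
F3 | step 9 | 5,7-bis(benzyloxy)-8-iodo-2-(4-methoxyphenyl)-4H-chromen-4-one | COc1ccc(-c2cc(=O)c3c(OCc4ccccc4)cc(OCc4ccccc4)c(I)c3o2)cc1
F4 | step 9 | 7-(benzyloxy)-2-[4-(benzyloxy)phenyl]-5-hydroxy-4H-chromen-4-one | O=c1cc(-c2ccc(OCc3ccccc3)cc2)oc2cc(OCc3ccccc3)cc(O)c12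
F5 | step 9 | 7-(benzyloxy)-2-[4-(benzyloxy)phenyl]-5-hydroxy-6-iodo-4H-chromen-4-one | O=c1cc(-c2ccc(OCc3ccccc3)cc2)oc2cc(OCc3ccccc3)c(I)c(O)c12
F6 | step 9 | 7-(benzyloxy)-2-[4-(benzyloxy)phenyl]-5-ethoxy-6-iodo-4H-chromen-4-one | CCOc1c(I)c(OCc2ccccc2)cc2oc(-c3ccc(OCc4ccccc4)cc3)cc(=O)c12
F7 | step 9 | 7-(benzyloxy)-2-[4-(benzyloxy)phenyl]-5-ethoxy-6-(4,4,5,5-tetramethyl-1,3,2-dioxaborolan-2-yl)-4H-chromen-4-one | CCOc1c(B2OC(C)(C)C(C)(C)O2)c(OCc2ccccc2)cc2oc(-c3ccc(OCc4ccccc4)cc3)cc(=O)c12
F8 | step 11 | (E)-1-{4-(benzyloxy)-3-[4,6-bis(benzyloxy)-2-hydroxy-3-iodophenyl]-2-ethoxy-6-hydroxyphenyl}-3-[4-(benzyloxy)phenyl]prop-2-en-1-one | CCOc1c(C(=O)/C=C/c2ccc(OCc3ccccc3)cc2)c(O)cc(OCc2ccccc2)c1-c1c(O)c(I)c(OCc2ccccc2)cc1OCc1ccccc1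
F9 | step 11 | 5,7-bis(benzyloxy)-8-{6-(benzyloxy)-3-[(E)-3-(4-(benzyloxy)phenyl)acryloyl]-2-ethoxy-4-hydroxyphenyl}-2-(4-methoxyphenyl)-4H-chromen-4-one | COc1ccc(-c2cc(=O)c3c(OCc4ccccc4)cc(OCc4ccccc4)c(-c4c(OCc5ccccc5)cc(O)c(C(=O)/C=C/c5ccc(OCc6ccccc6)cc5)c4OCC)c3o2)cc1
F10 | step 14 | 8-[5-ethoxy-7-hydroxy-2-(4-hydroxyphenyl)-4-oxo-4H-chromen-6-yl]-5,7-dihydroxy-2-(4-methoxyphenyl)-4H-chromen-4-one | COc1ccc(-c2cc(=O)c3c(O)cc(O)c(-c4c(O)cc5oc(-c6ccc(O)cc6)cc(=O)c5c4OCC)c3o2)cc1
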